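## Structural features

The target is an achiral flavone: a benzene ring A fused to a 4-pyranone ring C, with a 2,4-dihydroxyphenyl ring B bonded to C2. Ring A has the phloroglucinol oxygen pattern, with the ring oxygen O1 on C8a and free hydroxyls on C5 and C7. C6, between the two hydroxyls, carries a 3-hydroxy-3-methylbutyl chain (a hydrated prenyl group), and C8 is unsubstituted. There are no stereocentres, so no configuration has to be set or protected. The fragile points are the tertiary alcohol, which acid would close onto O5 or O7 as a 2,2-dimethylchroman or dehydrate, the air-sensitive free polyphenol, and the reducible C2–C3 double bond. The real difficulty is regiochemical: C6 and C8 of a 5,7-dihydroxyflavone cannot be told apart reliably by direct alkylation, so the chain must be placed before ring C exists, and the final unmasking must be neutral. The key step uses the fact that C8a bears O1 and the neighbouring C4a bears the C4 carbonyl carbon, with the C5 oxygen next to C4a. That pattern is what an aryne across C4a–C8a leaves when it inserts into the C–O bond of a carboxylic acid, and the C5 oxygen polarises the aryne so that oxygen lands on C8a.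

## Logic of the disconnections

22 from 21. The last cut removes five O–CH2 bonds: four aryl O–benzyl bonds and the acetal O–CH2 bond on the tertiary oxygen. This leaves a fully masked precursor with no O–H that could quench an aryl anion and no phenol that could attack the tertiary carbon. The gain is that all five hydroxyls appear in one neutral operation. The demand is that hydrogenolysis spares the C2–C3 double bond and the C4 carbonyl and leaves the tertiary C–O bond alone.

21 from 13 and 18, through 20 and 19. Three bonds are cut: O1–C2, which opens ring C to 20, then C8a–O1 and C4a–C4 together, which leads to 19 and 18; 19 is traced to 13. These bonds join ring A to the rest, so cutting them gives two halves of similar size, each with its substitution complete. The gain is one ring and three skeletal bonds in one operation, with the C6/C8 question moved onto a simple benzene. The demands are that oxygen adds to C8a and acyl to C4a, that the acyl shift outruns protonation of the aryl anion, and that closure is 6-endo.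

13 from 10, through 12 and 11. The C4a–Si and O–S bonds are cut. Both groups can be placed from a phenol with an ortho bromine, so the aryne precursor reduces to a bromophenol. The demand is that bromine–lithium exchange is faster than any deprotonation of a benzylic O–CH2 group.

10 from 9, and 9 from 8. The C–Br bond is cut, then the phenolic hydrogen is exchanged for a silyl group. In 9 the position para to the hydroxyl is blocked and the two ortho positions are equivalent, so no regiochemical question remains. The demand is monobromination, and desilylation that leaves the acetal untouched.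

8 from 7, and 7 from 6. The acetal O–CH2 bond is cut, then the C3''–O bond, which turns the tertiary alcohol into a trisubstituted alkene. The gain is that the chain becomes a plain prenyl group. The demand is Markovnikov hydration under conditions that keep the aryl silyl ether.

6 from 2 and 3, through 5 and 4, and 2 from 1. The C6–C1'' bond is cut. In 2 the position between the two benzyloxy groups is the only one flanked by two coordinating ether oxygens, so the symmetry of 1 fixes where the chain goes. The demand is ring metalation without attack on a benzylic O–CH2 group, and allylation at the primary carbon of 3.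

18 from 16, through 17, then 15 and 14. The C–CO2H bond is cut, then the alkyne is traced to an aldehyde carbon by one-carbon homologation, then the two O–benzyl bonds are cut. The gain is a purchasable aldehyde. The demand is that the alkynide is formed cold enough to leave the benzyl ethers alone.

## Other disconnections considered

Alternative 1: The cut is at the two C3''–CH3 bonds. The forward step is double addition of MeMgBr to the lactone carbonyl of the lactone-bridged flavone A1 (a six-membered aryl lactone spanning O5 and C6), which would give A2 and release the C5 hydroxyl.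
- In its favour: the lactone masks O5 and carries the chain carbons at once, and the tertiary alcohol appears late and free. No hydration, no acetal and no aryne are needed.
- Better than the chosen plan on one point: A2 is three benzyl ethers from the target, so the final hydrogenolysis would release no formaldehyde.
- Against it: the Grignard reagent must finish both additions at the lactone carbon before it touches C4 or C2 of ring C, and chromones are known to accept organomagnesium reagents at both. The only protection is the higher electrophilicity of an aryl ester and the magnesium chelate formed at O5 after ring opening.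
- Against it on structure: A1 needs three differently treated oxygens on ring A and acylation at the less activated of two open carbons. The chosen plan gets its regiochemistry from the symmetry of 1.
- Step economy: equal after the key step (one hydrogenolysis each), but probably worse before it.

Alternative 2: The cut is at C4a–C5. The forward step is a base-mediated intramolecular Claisen condensation of the pyranonyl β-ketoester A3, which would close ring A and aromatise to the 5,7-diol A4.
- In its favour: it is biomimetic and needs no protecting group on ring A.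
- Equal to the chosen plan: the chain position is unambiguous, because the chain sits on the α-carbon of the ketoester.
- Better than the chosen plan: it avoids organolithium chemistry next to benzyl ethers and hot fluoride.
- Against it: A4 carries an unhydrated prenyl group between two free phenols. Ionic hydration there would favour chroman formation, and the alkene would have to be hydrated before any hydrogenolysis. At least two steps would follow the key step, against one in the chosen plan.
- Against it on mechanism: bond formation is needed at the γ-position (C4a) of an extended enolate while the most acidic proton lies between the two carbonyls of the ketoester. O-acylation and aldol pathways compete.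
- Against it on step economy: A3 is a sensitive polycarbonyl compound whose assembly is unlikely to be shorter than the route to 13.

Alternative 3: The cut takes four bonds of ring A: C8a–C8, C5–C6, C7–C8 and C4a–C5. The forward step is irradiation of the pyranonyl diazoketone A5 with the siloxyalkyne A6. Wolff rearrangement, ketene–alkyne [2+2] addition, four-electron ring opening and six-electron closure would give A7.
- In its favour: it is the most convergent of the four plans, and better than the chosen plan in bonds formed per step.
- Equal to the chosen plan: regiocontrol. The chain comes from the alkyne carbon, O7 from the siloxy group and O5 from the ketene carbonyl.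
- Better than the chosen plan: the tertiary oxygen is carried as a silyl ether, so no formaldehyde is released.
- Against it: the pyranone is itself a chromophore prone to photochemical rearrangement. The alkene that must join the six-electron closure is the endocyclic double bond of a vinylogous ester.
- Against it on safety and handling: A5 requires diazo chemistry on an electron-poor heterocycle, and A6 is a moisture-sensitive ynol ether.
- Against it on step economy: A7 needs fluoride desilylation and hydrogenolysis as separate operations.
- Overall: its mechanism is less predictable here than the polar aryne insertion.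

Key step: step 11

Remark on the chemistry: positions are numbered as in a flavone (O1, C2–C4, C4a, C5–C8, C8a; chain C1''–C3'' from the ring), also for the benzene precursors. Compounds 1, 3 and 14 are assumed purchasable.

Check of structures: in 13 the triflate is on the future C8a and the silyl group on the future C4a, beside the C5 benzyloxy group. Compounds 13, 18 and 21 map atom for atom onto 22, so no structure needed correction.

Design choices made here:
- a triisopropylsilyl group as the temporary phenol mask;
- copper-mediated prenylation;
- neutral radical hydration;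
- buffered desilylation.

Step 1
Reactants: 1 3,5-bis(benzyloxy)phenol
Product: 2 [3,5-bis(benzyloxy)phenoxy]tri(propan-2-yl)silane
Conditions: TIPSCl, imidazole, DMF, rt
Reagents that add atoms: chlorotri(propan-2-yl)silane (TIPSCl), CC(C)[Si](Cl)(C(C)C)C(C)C
Why: Standard silyl ether formation on a phenol; the bulky triisopropylsilyl group resists n-BuLi and shields both neighbouring ring positions, so the next metalation is steered to the carbon between the benzyl ethers.

Step 2
Reactants: 2 [3,5-bis(benzyloxy)phenoxy]tri(propan-2-yl)silane; 3 1-bromo-3-methylbut-2-ene (prenyl bromide)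
Product: 6 [3,5-bis(benzyloxy)-4-(3-methylbut-2-en-1-yl)phenoxy]tri(propan-2-yl)silane, via aryllithium 4 (not isolated), via arylcopper 5 (not isolated)
Conditions: n-BuLi, THF, 0 °C; CuI, −40 °C; 3, −40 → 0 °C
Reagents that add atoms: none
Why: Directed ortho-metalation: the C–H between the two benzyloxy groups is activated by both ether oxygens, while the hindered silyloxy group directs poorly. Transmetalation to monovalent copper and SN2 allylation at the primary carbon of 3 should give the linear prenyl arene and suppress halogen–metal exchange with the allylic bromide.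

Step 3
Reactants: 6 [3,5-bis(benzyloxy)-4-(3-methylbut-2-en-1-yl)phenoxy]tri(propan-2-yl)silane
Product: 7 4-{2,6-bis(benzyloxy)-4-[(triisopropylsilyl)oxy]phenyl}-2-methylbutan-2-ol
Conditions: Co(acac)2 (20 mol%), PhSiH3, O2 (1 atm), THF/i-PrOH, rt
Reagents that add atoms: dioxygen, O=O
Why: Mukaiyama hydration: hydrogen-atom transfer from a cobalt hydride gives the tertiary radical, O2 traps it and the silane reduces the peroxide, so the Markovnikov tertiary alcohol forms under neutral conditions that leave the aryl silyl ether and benzyl ethers alone.

Step 4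
Reactants: 7 4-{2,6-bis(benzyloxy)-4-[(triisopropylsilyl)oxy]phenyl}-2-methylbutan-2-ol
Product: 8 (3,5-bis(benzyloxy)-4-{3-[(benzyloxy)methoxy]-3-methylbutyl}phenoxy)tri(propan-2-yl)silane
Conditions: BOMCl, iPr2NEt, Bu4NI (cat.), ClCH2CH2Cl, 50 °C
Reagents that add atoms: benzyl chloromethyl ether (BOMCl), ClCOCc1ccccc1
Why: Alkoxymethylation of a tertiary alcohol by the reactive iodomethyl ether formed in situ; the acetal removes the only protic site before the organolithium, triflation and aryne steps and later falls to hydrogenolysis with the benzyl ethers.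

Step 5
Reactants: 8 (3,5-bis(benzyloxy)-4-{3-[(benzyloxy)methoxy]-3-methylbutyl}phenoxy)tri(propan-2-yl)silane
Product: 9 3,5-bis(benzyloxy)-4-{3-[(benzyloxy)methoxy]-3-methylbutyl}phenol
Conditions: TBAF, AcOH, THF, 0 °C
Reagents that add atoms: none
Why: Fluoride cleavage of an aryl silyl ether; acetic acid buffers the electron-rich phenoxide against air oxidation, and acetal and benzyl ethers are inert to fluoride.

Step 6
Reactants: 9 3,5-bis(benzyloxy)-4-{3-[(benzyloxy)methoxy]-3-methylbutyl}phenol
Product: 10 3,5-bis(benzyloxy)-4-{3-[(benzyloxy)methoxy]-3-methylbutyl}-2-bromophenol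
Conditions: NBS (1.0 equiv), CH2Cl2, −78 → 0 °C
Reagents that add atoms: N-bromosuccinimide, O=C1CCC(=O)N1Br
Why: Electrophilic aromatic bromination ortho to the free hydroxyl; the para position is blocked, the two ortho positions are equivalent, and one equivalent at low temperature should limit dibromination.

Step 7
Reactants: 10 3,5-bis(benzyloxy)-4-{3-[(benzyloxy)methoxy]-3-methylbutyl}-2-bromophenol
Product: 13 3,5-bis(benzyloxy)-4-{3-[(benzyloxy)methoxy]-3-methylbutyl}-2-(trimethylsilyl)phenyl trifluoromethanesulfonate, via trimethylsilyl ether 11 (not isolated), via lithium 2-silylphenoxide 12 (not isolated)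
Conditions: HMDS, THF, 65 °C, then evaporation; n-BuLi, THF, −100 → −80 °C; Tf2O, −100 → −70 °C
Reagents that add atoms: hexamethyldisilazane, C[Si](C)(C)N[Si](C)(C)C; trifluoromethanesulfonic anhydride, O=S(=O)(OS(=O)(=O)C(F)(F)F)C(F)(F)F
Why: O-silylation, bromine–lithium exchange and retro-Brook rearrangement (1,3 shift of silicon from oxygen to carbon) give the ortho-silyl phenoxide, which is triflated in the same flask. This is the standard passage from an ortho-bromophenol to an ortho-silylaryl triflate, and exchange at −100 °C should outrun deprotonation of the benzylic positions.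

Step 8
Reactants: 14 2,4-dihydroxybenzaldehyde
Product: 15 2,4-bis(benzyloxy)benzaldehyde
Conditions: BnBr (2.5 equiv), K2CO3, DMF, 60 °C
Reagents that add atoms: benzyl bromide, BrCc1ccccc1
Why: Williamson ether synthesis; warming and excess bromide are needed because the 2-hydroxyl is hydrogen-bonded to the aldehyde.

Step 9
Reactants: 15 2,4-bis(benzyloxy)benzaldehyde
Product: 16 2,4-bis(benzyloxy)-1-(2,2-dibromoethenyl)benzene
Conditions: CBr4, PPh3, Zn, CH2Cl2, rt
Reagents that add atoms: tetrabromomethane, BrC(Br)(Br)Br
Why: First stage of the Corey–Fuchs homologation: Wittig-type olefination of the aldehyde by the dibromomethylene ylide, with zinc as the bromine acceptor so that the medium stays neutral.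

Step 10
Reactants: 16 2,4-bis(benzyloxy)-1-(2,2-dibromoethenyl)benzene
Product: 18 3-[2,4-bis(benzyloxy)phenyl]prop-2-ynoic acid, via lithium alkynide 17 (not isolated)
Conditions: n-BuLi (2.2 equiv), THF, −78 °C; CO2 (g), −78 °C → rt; aq. HCl to pH 3
Reagents that add atoms: carbon dioxide, O=C=O
Why: Second stage of the Corey–Fuchs sequence: bromine–lithium exchange, loss of LiBr with 1,2-shift and deprotonation give the lithium alkynide, which is carboxylated by CO2; at −78 °C the benzyl ethers are not attacked.

Step 11
Reactants: 13 3,5-bis(benzyloxy)-4-{3-[(benzyloxy)methoxy]-3-methylbutyl}-2-(trimethylsilyl)phenyl trifluoromethanesulfonate; 18 3-[2,4-bis(benzyloxy)phenyl]prop-2-ynoic acid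
Product: 21 5,7-bis(benzyloxy)-2-[2,4-bis(benzyloxy)phenyl]-6-{3-[(benzyloxy)methoxy]-3-methylbutyl}-4H-chromen-4-one, via aryne 19 (not isolated), via ortho-hydroxyaryl ynone 20 (not isolated)
Conditions: CsF (4 equiv), THF, 125 °C, sealed tube (13 in slight excess, rigorously dry)
Reagents that add atoms: none
Why: Fluoride attacks silicon in 13 and loss of triflate releases aryne 19, while CsF also turns 18 into its cesium carboxylate; the carboxylate oxygen adds to the aryne carbon that becomes C8a, the aryl anion at C4a attacks the ester carbonyl, and the strained four-membered alkoxide opens to the phenoxide of ynone 20, a net insertion of the aryne into the acyl C–O bond. The closest known reaction type is the CsF-promoted insertion of arynes from ortho-silylaryl triflates into the C–O bond of carboxylic acids, which gives ortho-hydroxyaryl ketones and, with unsaturated acids, chromanones by conjugate closure in the same pot. Ring C then closes by 6-endo-dig oxa-Michael addition of the C8a phenoxide to C2, the β-carbon of the ynone and its electronically matched terminus, and protonation at C3 gives the pyranone. No stereocentre is formed. The step needs oxygen on C8a and acyl on C4a: the benzyloxy group at C5 withdraws inductively and distorts the aryne, so the nucleophile attacks the remote carbon C8a and the negative charge develops at C4a beside that oxygen. It also needs the acyl shift to outrun protonation of the aryl anion (simple O-arylation), which is served by the aprotic medium, by the absence of any O–H or N–H group in 13, and by the high temperature that favours the intramolecular pathway. Benzyl ethers, acetal and alkyne carry nothing that reacts with fluoride.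

Step 12
Reactants: 21 5,7-bis(benzyloxy)-2-[2,4-bis(benzyloxy)phenyl]-6-{3-[(benzyloxy)methoxy]-3-methylbutyl}-4H-chromen-4-one
Product: 22 2-(2,4-dihydroxyphenyl)-5,7-dihydroxy-6-(3-hydroxy-3-methylbutyl)-4H-chromen-4-one
Conditions: H2 (1 atm), 10% Pd/C, EtOAc/MeOH, rt, stopped when hydrogen uptake ends
Reagents that add atoms: none
Why: Catalytic hydrogenolysis cleaves the four benzylic C–O bonds and the benzyl C–O bond of the acetal, whose hemiacetal then loses formaldehyde (held as its hemiacetal by methanol). The neutral medium keeps the tertiary alcohol from cyclising onto O5 or O7, and the C2–C3 double bond of the pyranone is reduced much more slowly than benzyl ethers are cleaved.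

## Compound list

1 | 3,5-bis(benzyloxy)phenol | Oc1cc(OCc2ccccc2)cc(OCc2ccccc2)c1 | starting material
2 | [3,5-bis(benzyloxy)phenoxy]tri(propan-2-yl)silane | CC(C)[Si](Oc1cc(OCc2ccccc2)cc(OCc2ccccc2)c1)(C(C)C)C(C)C | intermediate
3 | 1-bromo-3-methylbut-2-ene (prenyl bromide) | CC(C)=CCBr | starting material
4 | {2,6-bis(benzyloxy)-4-[(triisopropylsilyl)oxy]phenyl}lithium | [Li]c1c(OCc2ccccc2)cc(O[Si](C(C)C)(C(C)C)C(C)C)cc1OCc1ccccc1 | intermediate (not isolated)
5 | {2,6-bis(benzyloxy)-4-[(triisopropylsilyl)oxy]phenyl}copper | [Cu]c1c(OCc2ccccc2)cc(O[Si](C(C)C)(C(C)C)C(C)C)cc1OCc1ccccc1 | intermediate (not isolated)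
6 | [3,5-bis(benzyloxy)-4-(3-methylbut-2-en-1-yl)phenoxy]tri(propan-2-yl)silane | CC(C)=CCc1c(OCc2ccccc2)cc(O[Si](C(C)C)(C(C)C)C(C)C)cc1OCc1ccccc1 | intermediate
7 | 4-{2,6-bis(benzyloxy)-4-[(triisopropylsilyl)oxy]phenyl}-2-methylbutan-2-ol | CC(C)(O)CCc1c(OCc2ccccc2)cc(O[Si](C(C)C)(C(C)C)C(C)C)cc1OCc1ccccc1 | intermediate
8 | (3,5-bis(benzyloxy)-4-{3-[(benzyloxy)methoxy]-3-methylbutyl}phenoxy)tri(propan-2-yl)silane | CC(C)(OCOCc1ccccc1)CCc1c(OCc2ccccc2)cc(O[Si](C(C)C)(C(C)C)C(C)C)cc1OCc1ccccc1 | intermediate
9 | 3,5-bis(benzyloxy)-4-{3-[(benzyloxy)methoxy]-3-methylbutyl}phenol | CC(C)(OCOCc1ccccc1)CCc1c(OCc2ccccc2)cc(O)cc1OCc1ccccc1 | intermediate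
10 | 3,5-bis(benzyloxy)-4-{3-[(benzyloxy)methoxy]-3-methylbutyl}-2-bromophenol | CC(C)(OCOCc1ccccc1)CCc1c(OCc2ccccc2)cc(O)c(Br)c1OCc1ccccc1 | intermediate
11 | (3,5-bis(benzyloxy)-4-{3-[(benzyloxy)methoxy]-3-methylbutyl}-2-bromophenoxy)trimethylsilane | CC(C)(OCOCc1ccccc1)CCc1c(OCc2ccccc2)cc(O[Si](C)(C)C)c(Br)c1OCc1ccccc1 | intermediate (not isolated)
12 | lithium 3,5-bis(benzyloxy)-4-{3-[(benzyloxy)methoxy]-3-methylbutyl}-2-(trimethylsilyl)phenolate | CC(C)(OCOCc1ccccc1)CCc1c(OCc2ccccc2)cc(O[Li])c([Si](C)(C)C)c1OCc1ccccc1 | intermediate (not isolated)
13 | 3,5-bis(benzyloxy)-4-{3-[(benzyloxy)methoxy]-3-methylbutyl}-2-(trimethylsilyl)phenyl trifluoromethanesulfonate | CC(C)(OCOCc1ccccc1)CCc1c(OCc2ccccc2)cc(OS(=O)(=O)C(F)(F)F)c([Si](C)(C)C)c1OCc1ccccc1 | intermediate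
14 | 2,4-dihydroxybenzaldehyde | O=Cc1ccc(O)cc1O | starting material
15 | 2,4-bis(benzyloxy)benzaldehyde | O=Cc1ccc(OCc2ccccc2)cc1OCc1ccccc1 | intermediate
16 | 2,4-bis(benzyloxy)-1-(2,2-dibromoethenyl)benzene | BrC(Br)=Cc1ccc(OCc2ccccc2)cc1OCc1ccccc1 | intermediate
17 | {[2,4-bis(benzyloxy)phenyl]ethynyl}lithium | [Li]C#Cc1ccc(OCc2ccccc2)cc1OCc1ccccc1 | intermediate (not isolated)
18 | 3-[2,4-bis(benzyloxy)phenyl]prop-2-ynoic acid | OC(=O)C#Cc1ccc(OCc2ccccc2)cc1OCc1ccccc1 | intermediate
19 | 3,5-bis(benzyloxy)-4-{3-[(benzyloxy)methoxy]-3-methylbutyl}-1,2-didehydrobenzene (aryne) | CC(C)(OCOCc1ccccc1)CCC1=C(OCc2ccccc2)C#CC=C1OCc1ccccc1 | intermediate (not isolated)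
20 | 1-(4,6-bis(benzyloxy)-5-{3-[(benzyloxy)methoxy]-3-methylbutyl}-2-hydroxyphenyl)-3-[2,4-bis(benzyloxy)phenyl]prop-2-yn-1-one | CC(C)(OCOCc1ccccc1)CCc1c(OCc2ccccc2)cc(O)c(C(=O)C#Cc2ccc(OCc3ccccc3)cc2OCc2ccccc2)c1OCc1ccccc1 | intermediate (not isolated; present as its cesium phenoxide)
21 | 5,7-bis(benzyloxy)-2-[2,4-bis(benzyloxy)phenyl]-6-{3-[(benzyloxy)methoxy]-3-methylbutyl}-4H-chromen-4-one | CC(C)(OCOCc1ccccc1)CCc1c(OCc2ccccc2)cc2oc(-c3ccc(OCc4ccccc4)cc3OCc3ccccc3)cc(=O)c2c1OCc1ccccc1 | intermediate
22 | 2-(2,4-dihydroxyphenyl)-5,7-dihydroxy-6-(3-hydroxy-3-methylbutyl)-4H-chromen-4-one | CC(C)(O)CCc1c(O)cc2oc(-c3ccc(O)cc3O)cc(=O)c2c1O | target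

## Step count and risks

Total step count: 12. Longest linear sequence: 9 (steps 1–7, 11, 12); the acid branch is 3 steps (8–10).

Least certain steps:

**Step 11 (key step).** What may go wrong:
- protonation of the aryl anion before the acyl shift, by bifluoride, traces of water or the neighbouring benzylic O–CH2 group, which would stop at simple O-arylation;
- thermal decarboxylation of the cesium arylpropiolate before it meets the slowly released aryne;
- closure of the phenoxide onto the α-carbon (5-exo-dig) instead of C2.

Fallback with known chemistry: it sets out from 10 and 18 and returns to the route at 21, passing through 20, which is isolated on this path. Acid 18 would be coupled with N,O-dimethylhydroxylamine hydrochloride and a carbodiimide to the Weinreb amide N-methoxy-N-methyl-3-[2,4-bis(benzyloxy)phenyl]prop-2-ynamide F1. Bromophenol 10 would be treated with n-BuLi (2.2 equiv, THF, −78 °C), giving by O–H deprotonation and bromine–lithium exchange the dilithio species lithium 3,5-bis(benzyloxy)-4-{3-[(benzyloxy)methoxy]-3-methylbutyl}-2-lithiophenolate F2. Addition of F2 to F1 and aqueous work-up should give ynone 20. Et2NH in EtOH would then close 20 to 21 by conjugate addition of the amine and addition–elimination by the phenol, which enforces the 6-endo mode.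

**Step 2.** What may go wrong:
- deprotonation of a benzylic O–CH2 group followed by [1,2]-Wittig rearrangement;
- metalation beside the silyloxy group;
- allylation at the tertiary end of the allyl system.

The danger comes from the acidity of benzylic ether hydrogens towards alkyllithiums.

Fallback: it sets out from 1 and returns at 7, replacing steps 1–3.
- Vilsmeier–Haack formylation of 1 (POCl3, DMF, then aqueous NaOAc) should go mainly para to the hydroxyl and give 2,6-bis(benzyloxy)-4-hydroxybenzaldehyde F3.
- Silylation (TIPSCl, imidazole) would give 2,6-bis(benzyloxy)-4-[(triisopropylsilyl)oxy]benzaldehyde F4.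
- Wittig reaction with Ph3P=CHC(O)CH3 in hot toluene would give (3E)-4-{2,6-bis(benzyloxy)-4-[(triisopropylsilyl)oxy]phenyl}but-3-en-2-one F5.
- Conjugate reduction with catalytic [(Ph3P)CuH]6 and PhSiH3 would give 4-{2,6-bis(benzyloxy)-4-[(triisopropylsilyl)oxy]phenyl}butan-2-one F6.
- MeMgBr in THF at 0 °C would convert F6 into 7.

No benzyl ether meets a strong base on this path.

**Step 7.** What may go wrong:
- hydrolysis of the labile O-silyl ether before the exchange;
- protonation of the aryllithium before silicon migrates into the crowded position between oxygen and benzyloxy;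
- incomplete triflation of the hindered phenoxide.

Fallback: it sets out from 10 and returns at 13. The dilithio species F2 (formed from 10 as described under step 11) would be quenched with excess TMSCl to give [3,5-bis(benzyloxy)-4-{3-[(benzyloxy)methoxy]-3-methylbutyl}-2-(trimethylsilyl)phenoxy]trimethylsilane F7, so the C–Si bond is made by direct capture and not by migration. K2CO3 in MeOH at 0 °C would cleave only the O–Si bond and give 3,5-bis(benzyloxy)-4-{3-[(benzyloxy)methoxy]-3-methylbutyl}-2-(trimethylsilyl)phenol F8. Tf2O and pyridine in CH2Cl2 at 0 °C would convert F8 into 13.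

**Step 12.** What may go wrong:
- saturation of the C2–C3 double bond before the last benzyl ether or the acetal is cleaved;
- hydroxymethylation of the electron-rich C8 position by the released formaldehyde.

Dilution and methanol as cosolvent are the first precautions.

Fallback: it sets out from 21 and returns at 22. The hydrogenation would be run deliberately to the end over Pd(OH)2/C, to the racemic flavanone 2-(2,4-dihydroxyphenyl)-5,7-dihydroxy-6-(3-hydroxy-3-methylbutyl)-2,3-dihydro-4H-chromen-4-one F9. The C2–C3 double bond would then be restored by the known iodine-mediated dehydrogenation of flavanones (I2, pyridine, 90 °C), with the base buffering the tertiary alcohol against acid.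

## Further compounds

F1 | step 11 | N-methoxy-N-methyl-3-[2,4-bis(benzyloxy)phenyl]prop-2-ynamide | CON(C)C(=O)C#Cc1ccc(OCc2ccccc2)cc1OCc1ccccc1
F2 | step 11 | lithium 3,5-bis(benzyloxy)-4-{3-[(benzyloxy)methoxy]-3-methylbutyl}-2-lithiophenolate | CC(C)(OCOCc1ccccc1)CCc1c(OCc2ccccc2)cc(O[Li])c([Li])c1OCc1ccccc1
F3 | step 2 | 2,6-bis(benzyloxy)-4-hydroxybenzaldehyde | O=Cc1c(OCc2ccccc2)cc(O)cc1OCc1ccccc1
F4 | step 2 | 2,6-bis(benzyloxy)-4-[(triisopropylsilyl)oxy]benzaldehyde | O=Cc1c(OCc2ccccc2)cc(O[Si](C(C)C)(C(C)C)C(C)C)cc1OCc1ccccc1
F5 | step 2 | (3E)-4-{2,6-bis(benzyloxy)-4-[(triisopropylsilyl)oxy]phenyl}but-3-en-2-one | CC(=O)/C=C/c1c(OCc2ccccc2)cc(O[Si](C(C)C)(C(C)C)C(C)C)cc1OCc1ccccc1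
F6 | step 2 | 4-{2,6-bis(benzyloxy)-4-[(triisopropylsilyl)oxy]phenyl}butan-2-one | CC(=O)CCc1c(OCc2ccccc2)cc(O[Si](C(C)C)(C(C)C)C(C)C)cc1OCc1ccccc1
F7 | step 7 | [3,5-bis(benzyloxy)-4-{3-[(benzyloxy)methoxy]-3-methylbutyl}-2-(trimethylsilyl)phenoxy]trimethylsilane | CC(C)(OCOCc1ccccc1)CCc1c(OCc2ccccc2)cc(O[Si](C)(C)C)c([Si](C)(C)C)c1OCc1ccccc1
F8 | step 7 | 3,5-bis(benzyloxy)-4-{3-[(benzyloxy)methoxy]-3-methylbutyl}-2-(trimethylsilyl)phenol | CC(C)(OCOCc1ccccc1)CCc1c(OCc2ccccc2)cc(O)c([Si](C)(C)C)c1OCc1ccccc1
F9 | step 12 | 2-(2,4-dihydroxyphenyl)-5,7-dihydroxy-6-(3-hydroxy-3-methylbutyl)-2,3-dihydro-4H-chromen-4-one (racemic) | CC(C)(O)CCc1c(O)cc2OC(CC(=O)c2c1O)c1ccc(O)cc1O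
A1 | alternative 1 | 5-(benzyloxy)-8-[2,4-bis(benzyloxy)phenyl]-3,4-dihydro-2H,10H-pyrano[2,3-f]chromene-2,10-dione (lactone-bridged flavone) | O=C1CCc2c(OCc3ccccc3)cc3oc(-c4ccc(OCc5ccccc5)cc4OCc4ccccc4)cc(=O)c3c2O1
A2 | alternative 1 | 7-(benzyloxy)-2-[2,4-bis(benzyloxy)phenyl]-5-hydroxy-6-(3-hydroxy-3-methylbutyl)-4H-chromen-4-one | CC(C)(O)CCc1c(OCc2ccccc2)cc2oc(-c3ccc(OCc4ccccc4)cc3OCc3ccccc3)cc(=O)c2c1O
A3 | alternative 2 | methyl 2-({6-[2,4-bis(benzyloxy)phenyl]-4-oxo-4H-pyran-2-yl}acetyl)-5-methylhex-4-enoate | COC(=O)C(CC=C(C)C)C(=O)Cc1cc(=O)cc(-c2ccc(OCc3ccccc3)cc2OCc2ccccc2)o1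
A4 | alternative 2 | 2-[2,4-bis(benzyloxy)phenyl]-5,7-dihydroxy-6-(3-methylbut-2-en-1-yl)-4H-chromen-4-one | CC(C)=CCc1c(O)cc2oc(-c3ccc(OCc4ccccc4)cc3OCc3ccccc3)cc(=O)c2c1O
A5 | alternative 3 | 1-{6-[2,4-bis(benzyloxy)phenyl]-4-oxo-4H-pyran-2-yl}-2-diazoethan-1-one | [N-]=[N+]=CC(=O)c1cc(=O)cc(-c2ccc(OCc3ccccc3)cc2OCc2ccccc2)o1
A6 | alternative 3 | triisopropyl({5-methyl-5-[(triethylsilyl)oxy]hex-1-yn-1-yl}oxy)silane | CC[Si](CC)(CC)OC(C)(C)CCC#CO[Si](C(C)C)(C(C)C)C(C)C
A7 | alternative 3 | 2-[2,4-bis(benzyloxy)phenyl]-5-hydroxy-6-{3-methyl-3-[(triethylsilyl)oxy]butyl}-7-(triisopropylsilyloxy)-4H-chromen-4-one | CC(C)(O[Si](CC)(CC)CC)CCc1c(O[Si](C(C)C)(C(C)C)C(C)C)cc2oc(-c3ccc(OCc4ccccc4)cc3OCc3ccccc3)cc(=O)c2c1O
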